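## Retrosynthetic overview

1. Numbering (naphthalen-2(3H)-one): ring B = C1, C2 (C=O), C3 (CHOH), C4, C4a, C8a; ring A = C4a (CH3), C5 (CH3), C6 (O-acyl), C7=C8, C8a. Last bonds cut: the C6–O ester bond (alcohol 20 + protected dienoic acid 29, made from (S)-2-methylglycidol) and the C3–O bond (Rubottom oxidation of the dienone).
2. Key disconnection: ring B is removed in one retro-Robinson annulation, C4–C4a (Michael addition) and C1=C8a (aldol condensation), giving cyclohexenone 9 and the four-carbon α-silyl vinyl ketone 10.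
3. Enabling feature: ring B is a cyclohex-2-enone whose β-carbon C8a and γ-carbon C4a both lie in ring A. C8a is a latent ketone carbon, the methyl-bearing quaternary C4a is its α-carbon, and C1–C2(=O)–C3–C4 is a methyl vinyl ketone unit. Because ring A already holds C7=C8, the α′-enolate of that enone gives the linear C7=C8–C8a=C1–C2=O dienone directly.
4. Ring A (all six carbons and the C6 oxygen) comes from 4-methoxyphenol: oxidative dearomatization to the quinone monoketal, then copper-catalysed enantioselective methyl addition to the prochiral dienone. That stereocentre relays chirality to C5 (trans methylation) and C6 (reduction), is erased in the annulation enolate and is rebuilt as C4a.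
5. Ring order: ring A (from the arene) first, ring B second (key step), side chain last.

Key step: step 7

Assumption: the (S,R,R)-phosphoramidite is taken to deliver methyl to the same enone face as in its additions to cyclohex-2-enone, which corresponds to (5R)-3; if the sense were opposite, the (R,S,S)-ligand would be used and nothing else changes.
Remark: C6 of 9 is α to the ketone and may epimerise on handling; this is inconsequential because C6 becomes trigonal in the key step.

## Route

Step 1
Reactants: 1 4-methoxyphenol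
Product: 2 4,4-dimethoxycyclohexa-2,5-dien-1-one
Conditions: PhI(OAc)2, MeOH, 0 °C
Reagents that add atoms: methanol, CO
Why: Oxidative dearomatization of a para-alkoxyphenol by a trivalent-iodine oxidant (quinone monoketal formation), in which methanol attacks the para carbon of the iodine-activated phenol and turns the flat arene into a prochiral cross-conjugated dienone carrying both oxygens of ring A.

Step 2
Reactants: 2 4,4-dimethoxycyclohexa-2,5-dien-1-one
Product: 3 (5R)-4,4-dimethoxy-5-methylcyclohex-2-en-1-one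
Conditions: Cu(OTf)2 (2 mol %), (S,R,R)-O,O′-(1,1′-binaphthyl-2,2′-diyl) N,N-bis(1-phenylethyl)phosphoramidite (4 mol %), ZnMe2, toluene, −25 °C; aq. NH4Cl
Reagents that add atoms: dimethylzinc, C[Zn]C
Why: Copper/phosphoramidite-catalysed enantioselective conjugate addition of a dialkylzinc to a 4,4-dialkoxycyclohexa-2,5-dienone, a desymmetrization in which the chiral copper–methyl species selects one enantiotopic enone face, so that C5 should be set as R and the more hindered mono-adduct should resist a second addition.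

Step 3
Reactants: 3 (5R)-4,4-dimethoxy-5-methylcyclohex-2-en-1-one
Product: 5 (5R,6R)-4,4-dimethoxy-5,6-dimethylcyclohex-2-en-1-one, via lithium enolate 4 (not isolated)
Conditions: LiN(i-Pr)2, THF, −78 °C; MeI, −78 → −20 °C
Reagents that add atoms: iodomethane, CI
Why: Kinetic α′-enolate alkylation, in which iodomethane should approach C6 anti to the adjacent C5 methyl and give the trans-5,6 product, so that the catalyst-made centre relays its chirality to C6 (the future C5 of the decalin).

Step 4
Reactants: 5 (5R,6R)-4,4-dimethoxy-5,6-dimethylcyclohex-2-en-1-one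
Product: 6 (1S,5R,6R)-4,4-dimethoxy-5,6-dimethylcyclohex-2-en-1-ol
Conditions: 2-methyl-CBS-oxazaborolidine (20 mol %, enantiomer matched to the required C1 configuration), BH3·SMe2, THF, −30 °C; MeOH, then aq. work-up
Reagents that add atoms: none
Why: Corey–Bakshi–Shibata 1,2-reduction of an enone, in which the bulky catalyst–borane complex should deliver hydride anti to the α-methyl at C6, the same face the chosen catalyst enantiomer selects when the alkenyl arm is the larger group (matched case), so the new 1S carbinol should be cis to the C6 methyl without conjugate reduction.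

Step 5
Reactants: 6 (1S,5R,6R)-4,4-dimethoxy-5,6-dimethylcyclohex-2-en-1-ol
Product: 8 1-({[(1S,5R,6R)-4,4-dimethoxy-5,6-dimethylcyclohex-2-en-1-yl]oxy}methyl)-4-methoxybenzene, via sodium alkoxide 7 (not isolated)
Conditions: NaH, THF/DMF, 0 °C; 4-MeOC6H4CH2Cl, Bu4NI (cat.), 0 °C → rt
Reagents that add atoms: 4-methoxybenzyl chloride, COc1ccc(CCl)cc1
Why: Williamson ether synthesis under basic conditions that leave the allylic ketal intact; the 4-methoxybenzyl ether survives aqueous acid, amide bases and methoxide and is later removed oxidatively in the presence of silyl ethers.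

Step 6
Reactants: 8 1-({[(1S,5R,6R)-4,4-dimethoxy-5,6-dimethylcyclohex-2-en-1-yl]oxy}methyl)-4-methoxybenzene
Product: 9 (4S,5R,6R)-4-[(4-methoxybenzyl)oxy]-5,6-dimethylcyclohex-2-en-1-one
Conditions: PPTS (cat.), acetone/H2O (10:1), rt
Reagents that add atoms: water, O
Why: Acid-catalysed hydrolysis of the dimethyl ketal through the allylic oxocarbenium ion unveils the enone (overall a 1,4-carbonyl transposition relative to 5), the mild acid being chosen to avoid loss of the C4 ether and aromatization.

Step 7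
Reactants: 9 (4S,5R,6R)-4-[(4-methoxybenzyl)oxy]-5,6-dimethylcyclohex-2-en-1-one; 10 3-(trimethylsilyl)but-3-en-2-one
Product: 15 (4aR,5R,6S)-6-[(4-methoxybenzyl)oxy]-4a,5-dimethyl-4,4a,5,6-tetrahydronaphthalen-2(3H)-one, via lithium dienolate 11 (not isolated), via Michael adduct 12 (not isolated), via diketone 13 (not isolated), via ketol 14 (not isolated)
Conditions: LiN(i-Pr)2, THF, −78 °C; 10, −78 → −30 °C; then NaOMe (cat.), MeOH, 0 °C → rt; aq. NH4Cl
Reagents that add atoms: none
Why: Robinson annulation in its α-silyl vinyl ketone form, run in one flask: LiN(i-Pr)2 removes the C6 proton of 9 under kinetic control to give the cross-conjugated enolate 11, which adds through C6 to the β-carbon of 10 (new C4–C4a bond), the α-silyl group stabilising the adduct enolate 12 so that proton transfer and polymerisation of the acceptor are suppressed. Methoxide in methanol then removes the silyl group to give diketone 13, whose methyl-ketone enolate closes ring B onto the ring A carbonyl in a 6-(enolendo)-exo-trig aldol addition (ketol 14), and loss of water places the new C1=C8a bond in conjugation with C7=C8 to give the linear dienone. The only new stereocentre, quaternary C4a, is substrate-controlled: the C5 methyl of 9 (pseudoaxial beside the enolate to avoid allylic strain with the C6 methyl) and the cis C4 ether lie on one face, so the acceptor should enter from the other face and the angular methyl should end cis to both. The relay stereocentre C6 of 9 is erased in the planar enolate, so its configuration is irrelevant. The step needs α′- over γ-deprotonation (kinetic base at −78 °C; the only γ-hydrogen, C4–H, is removed more slowly), 1,4- over 1,2-addition (tetrasubstituted enolate, silyl-shielded carbonyl of 10) and a single aldol regiochemistry (only the methyl group of 13 reaches the ring carbonyl through a six-membered transition state).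

Step 8
Reactants: 15 (4aR,5R,6S)-6-[(4-methoxybenzyl)oxy]-4a,5-dimethyl-4,4a,5,6-tetrahydronaphthalen-2(3H)-one
Product: 19 (3R,4aR,5R,6S)-6-[(4-methoxybenzyl)oxy]-4a,5-dimethyl-3-[(triethylsilyl)oxy]-4,4a,5,6-tetrahydronaphthalen-2(3H)-one, via lithium enolate 16 (not isolated), via silyl enol ether 17 (not isolated), via silyloxy epoxide 18 (not isolated)
Conditions: LiN(SiMe3)2, THF, −78 °C; Et3SiCl, −78 → 0 °C; then mCPBA, NaHCO3, CH2Cl2, −20 → 0 °C
Reagents that add atoms: chlorotriethylsilane, CC[Si](Cl)(CC)CC; 3-chloroperoxybenzoic acid, OOC(=O)c1cccc(Cl)c1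
Why: Rubottom oxidation: kinetic deprotonation at C3 (the only α′ position) gives the cross-conjugated silyl enol ether, whose electron-rich C2=C3 bond should be epoxidised anti to the axial C4a methyl, and opening with 1,4-silyl shift gives the α-silyloxy ketone with the equatorial 3R oxygen, which is also the thermodynamically preferred epimer.

Step 9
Reactants: 19 (3R,4aR,5R,6S)-6-[(4-methoxybenzyl)oxy]-4a,5-dimethyl-3-[(triethylsilyl)oxy]-4,4a,5,6-tetrahydronaphthalen-2(3H)-one
Product: 20 (3R,4aR,5R,6S)-6-hydroxy-4a,5-dimethyl-3-[(triethylsilyl)oxy]-4,4a,5,6-tetrahydronaphthalen-2(3H)-one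
Conditions: DDQ, CH2Cl2/pH 7 phosphate buffer (10:1), 0 °C
Reagents that add atoms: none
Why: Oxidative cleavage of the 4-methoxybenzyl ether (hydride abstraction from the electron-rich benzylic position, then hydrolysis of the oxocarbenium ion), which should leave the silyl ether and the electron-poor dienone untouched and does not break the C6–O bond.

Step 10
Reactants: 21 [(2S)-2-methyloxiran-2-yl]methanol
Product: 22 (2R)-2-methylbutane-1,2-diol
Conditions: MeMgBr (2.5 equiv), CuI (10 mol %), THF, −30 → 0 °C; aq. NH4Cl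
Reagents that add atoms: methylmagnesium bromide, C[Mg]Br
Why: Copper-catalysed Grignard opening of a 2,2-disubstituted epoxide at its unsubstituted carbon (SN2), which leaves the quaternary stereocentre untouched; a Payne rearrangement of the alkoxide would be degenerate and cannot erode the configuration.

Step 11
Reactants: 22 (2R)-2-methylbutane-1,2-diol
Product: 23 (2R)-2-methyl-1,2-bis[(triethylsilyl)oxy]butane
Conditions: Et3SiOTf (2.4 equiv), 2,6-lutidine, CH2Cl2, −78 → 0 °C
Reagents that add atoms: triethylsilyl trifluoromethanesulfonate, CC[Si](CC)(CC)OS(=O)(=O)C(F)(F)F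
Why: Silylation with a silyl triflate and a hindered pyridine base, reactive enough to protect the tertiary as well as the primary hydroxyl.

Step 12
Reactants: 23 (2R)-2-methyl-1,2-bis[(triethylsilyl)oxy]butane
Product: 25 (2R)-2-methyl-2-[(triethylsilyl)oxy]butanal, via alkoxysulfonium salt 24 (not isolated)
Conditions: (COCl)2, DMSO, CH2Cl2, −78 → −40 °C; Et3N, −78 °C → rt
Reagents that add atoms: none
Why: Swern oxidation applied directly to a primary triethylsilyl ether (oxidative deprotection), in which only the unhindered primary silyl ether is attacked by the chlorosulfonium salt while the tertiary one stays, so the water-soluble hydroxy aldehyde is never handled.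

Step 13
Reactants: 25 (2R)-2-methyl-2-[(triethylsilyl)oxy]butanal; 26 ethyl (2E)-4-(diethoxyphosphoryl)but-2-enoate
Product: 28 ethyl (2E,4E,6R)-6-methyl-6-[(triethylsilyl)oxy]octa-2,4-dienoate, via lithiated phosphonate 27 (not isolated)
Conditions: LiN(SiMe3)2, THF, −78 °C; then 25, −78 → 0 °C; aq. NH4Cl
Reagents that add atoms: none
Why: Vinylogous Horner–Wadsworth–Emmons olefination, in which the stabilised phosphonate anion should form the new C4=C5 bond with E geometry while the C2=C3 E geometry is carried over from the crotonate, and the non-enolisable aldehyde cannot epimerise.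

Step 14
Reactants: 28 ethyl (2E,4E,6R)-6-methyl-6-[(triethylsilyl)oxy]octa-2,4-dienoate
Product: 29 (2E,4E,6R)-6-methyl-6-[(triethylsilyl)oxy]octa-2,4-dienoic acid
Conditions: LiOH, THF/MeOH/H2O, rt; aq. HCl to pH 4 at 0 °C
Reagents that add atoms: lithium hydroxide, [Li+].[OH-]
Why: Saponification (acyl–oxygen ester hydrolysis) under conditions a hindered tertiary silyl ether should tolerate, with careful acidification to protect the acid-sensitive dienylic silyl ether.

Step 15
Reactants: 29 (2E,4E,6R)-6-methyl-6-[(triethylsilyl)oxy]octa-2,4-dienoic acid; 20 (3R,4aR,5R,6S)-6-hydroxy-4a,5-dimethyl-3-[(triethylsilyl)oxy]-4,4a,5,6-tetrahydronaphthalen-2(3H)-one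
Product: 31 (3R,4aR,5R,6S)-4a,5-dimethyl-2-oxo-3-[(triethylsilyl)oxy]-2,3,4,4a,5,6-hexahydronaphthalen-6-yl (2E,4E,6R)-6-methyl-6-[(triethylsilyl)oxy]octa-2,4-dienoate, via mixed anhydride 30 (not isolated)
Conditions: 2,4,6-Cl3C6H2COCl, Et3N, THF, rt; then 20, DMAP, toluene, rt → 40 °C
Reagents that add atoms: none
Why: Yamaguchi esterification, in which DMAP transfers the dienoyl group of the mixed anhydride to the hindered axial C6 hydroxyl with retention at C6 because the C6–O bond is not broken.

Step 16
Reactants: 31 (3R,4aR,5R,6S)-4a,5-dimethyl-2-oxo-3-[(triethylsilyl)oxy]-2,3,4,4a,5,6-hexahydronaphthalen-6-yl (2E,4E,6R)-6-methyl-6-[(triethylsilyl)oxy]octa-2,4-dienoate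
Product: 32 (3R,4aR,5R,6S)-3-hydroxy-4a,5-dimethyl-2-oxo-2,3,4,4a,5,6-hexahydronaphthalen-6-yl (2E,4E,6R)-6-hydroxy-6-methylocta-2,4-dienoate (CNP0260852.1)
Conditions: HF·pyridine, pyridine, THF, 0 °C → rt
Reagents that add atoms: none
Why: Fluoride-driven cleavage of both triethylsilyl ethers (Si–F bond formation) under buffered conditions that should spare the ester, the α-ketol and the tertiary dienylic alcohol.

## Compound list

1 | 4-methoxyphenol | COc1ccc(O)cc1 | starting material
2 | 4,4-dimethoxycyclohexa-2,5-dien-1-one | COC1(OC)C=CC(=O)C=C1 | intermediate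
3 | (5R)-4,4-dimethoxy-5-methylcyclohex-2-en-1-one | O=C1C=CC(OC)(OC)[C@H](C)C1 | intermediate
4 | lithium (3R)-4,4-dimethoxy-3-methylcyclohexa-1,5-dien-1-olate (lithium enolate of 3) | [Li]OC1=C[C@@H](C)C(OC)(OC)C=C1 | intermediate
5 | (5R,6R)-4,4-dimethoxy-5,6-dimethylcyclohex-2-en-1-one (trans) | O=C1C=CC(OC)(OC)[C@H](C)[C@H]1C | intermediate
6 | (1S,5R,6R)-4,4-dimethoxy-5,6-dimethylcyclohex-2-en-1-ol (OH cis to C6 methyl) | O[C@H]1C=CC(OC)(OC)[C@H](C)[C@H]1C | intermediate
7 | sodium alkoxide of 6 | [Na]O[C@H]1C=CC(OC)(OC)[C@H](C)[C@H]1C | intermediate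
8 | 1-({[(1S,5R,6R)-4,4-dimethoxy-5,6-dimethylcyclohex-2-en-1-yl]oxy}methyl)-4-methoxybenzene | COc1ccc(CO[C@H]2C=CC(OC)(OC)[C@H](C)[C@H]2C)cc1 | intermediate
9 | (4S,5R,6R)-4-[(4-methoxybenzyl)oxy]-5,6-dimethylcyclohex-2-en-1-one | COc1ccc(CO[C@H]2C=CC(=O)[C@H](C)[C@H]2C)cc1 | intermediate
10 | 3-(trimethylsilyl)but-3-en-2-one | CC(=O)C(=C)[Si](C)(C)C | starting material
11 | lithium cross-conjugated dienolate of 9 (enolate C1=C6) | COc1ccc(CO[C@H]2C=CC(O[Li])=C(C)[C@H]2C)cc1 | intermediate
12 | Michael adduct: lithium enolate of (4S,5R,6R)-4-[(4-methoxybenzyl)oxy]-5,6-dimethyl-6-[3-oxo-2-(trimethylsilyl)butyl]cyclohex-2-en-1-one (enolate geometry not defined) | COc1ccc(CO[C@H]2C=CC(=O)[C@](C)(CC([Si](C)(C)C)=C(C)O[Li])[C@H]2C)cc1 | intermediate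
13 | (4S,5R,6R)-4-[(4-methoxybenzyl)oxy]-5,6-dimethyl-6-(3-oxobutyl)cyclohex-2-en-1-one | COc1ccc(CO[C@H]2C=CC(=O)[C@](C)(CCC(C)=O)[C@H]2C)cc1 | intermediate
14 | (4aR,5R,6S,8aR)-8a-hydroxy-6-[(4-methoxybenzyl)oxy]-4a,5-dimethyl-3,4,4a,5,6,8a-hexahydronaphthalen-2(1H)-one (cis-fused ketol, drawn with OH cis to the 4a-methyl; either epimer dehydrates) | COc1ccc(CO[C@H]2C=C[C@]3(O)CC(=O)CC[C@]3(C)[C@H]2C)cc1 | intermediate
15 | (4aR,5R,6S)-6-[(4-methoxybenzyl)oxy]-4a,5-dimethyl-4,4a,5,6-tetrahydronaphthalen-2(3H)-one | COc1ccc(CO[C@H]2C=CC3=CC(=O)CC[C@]3(C)[C@H]2C)cc1 | intermediate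
16 | lithium enolate of 15 (enolate C2=C3) | COc1ccc(CO[C@H]2C=CC3=CC(O[Li])=CC[C@]3(C)[C@H]2C)cc1 | intermediate
17 | triethylsilyl enol ether of 15 (C2–OSiEt3, C2=C3) | COc1ccc(CO[C@H]2C=CC3=CC(O[Si](CC)(CC)CC)=CC[C@]3(C)[C@H]2C)cc1 | intermediate
18 | 2,3-epoxide of 17 (epoxide oxygen trans to the 4a-methyl, C2 bearing OSiEt3) | COc1ccc(CO[C@H]2C=CC3=C[C@]4(O[Si](CC)(CC)CC)O[C@@H]4C[C@]3(C)[C@H]2C)cc1 | intermediate
19 | (3R,4aR,5R,6S)-6-[(4-methoxybenzyl)oxy]-4a,5-dimethyl-3-[(triethylsilyl)oxy]-4,4a,5,6-tetrahydronaphthalen-2(3H)-one | COc1ccc(CO[C@H]2C=CC3=CC(=O)[C@H](O[Si](CC)(CC)CC)C[C@]3(C)[C@H]2C)cc1 | intermediate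
20 | (3R,4aR,5R,6S)-6-hydroxy-4a,5-dimethyl-3-[(triethylsilyl)oxy]-4,4a,5,6-tetrahydronaphthalen-2(3H)-one | O[C@H]1C=CC2=CC(=O)[C@H](O[Si](CC)(CC)CC)C[C@]2(C)[C@H]1C | intermediate
21 | [(2S)-2-methyloxiran-2-yl]methanol ((S)-2-methylglycidol) | C[C@]1(CO)CO1 | starting material
22 | (2R)-2-methylbutane-1,2-diol | CC[C@@](C)(O)CO | intermediate
23 | (2R)-2-methyl-1,2-bis[(triethylsilyl)oxy]butane | CC[C@@](C)(O[Si](CC)(CC)CC)CO[Si](CC)(CC)CC | intermediate
24 | dimethyl{(2R)-2-methyl-2-[(triethylsilyl)oxy]butoxy}sulfonium chloride | CC[C@@](C)(O[Si](CC)(CC)CC)CO[S+](C)C.[Cl-] | intermediate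
25 | (2R)-2-methyl-2-[(triethylsilyl)oxy]butanal | CC[C@@](C)(O[Si](CC)(CC)CC)C=O | intermediate
26 | ethyl (2E)-4-(diethoxyphosphoryl)but-2-enoate (triethyl 4-phosphonocrotonate) | CCOC(=O)/C=C/CP(=O)(OCC)OCC | starting material
27 | lithium salt of the C4 carbanion of 26 | [Li+].CCOC(=O)/C=C/[CH-]P(=O)(OCC)OCC | intermediate
28 | ethyl (2E,4E,6R)-6-methyl-6-[(triethylsilyl)oxy]octa-2,4-dienoate | CC[C@@](C)(O[Si](CC)(CC)CC)/C=C/C=C/C(=O)OCC | intermediate
29 | (2E,4E,6R)-6-methyl-6-[(triethylsilyl)oxy]octa-2,4-dienoic acid | CC[C@@](C)(O[Si](CC)(CC)CC)/C=C/C=C/C(=O)O | intermediate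
30 | (2E,4E,6R)-6-methyl-6-[(triethylsilyl)oxy]octa-2,4-dienoic 2,4,6-trichlorobenzoic anhydride | CC[C@@](C)(O[Si](CC)(CC)CC)/C=C/C=C/C(=O)OC(=O)c1c(Cl)cc(Cl)cc1Cl | intermediate
31 | (3R,4aR,5R,6S)-4a,5-dimethyl-2-oxo-3-[(triethylsilyl)oxy]-2,3,4,4a,5,6-hexahydronaphthalen-6-yl (2E,4E,6R)-6-methyl-6-[(triethylsilyl)oxy]octa-2,4-dienoate | CC[C@@](C)(O[Si](CC)(CC)CC)/C=C/C=C/C(=O)O[C@H]1C=CC2=CC(=O)[C@H](O[Si](CC)(CC)CC)C[C@]2(C)[C@H]1C | intermediate
32 | (3R,4aR,5R,6S)-3-hydroxy-4a,5-dimethyl-2-oxo-2,3,4,4a,5,6-hexahydronaphthalen-6-yl (2E,4E,6R)-6-hydroxy-6-methylocta-2,4-dienoate | CC[C@@](C)(O)/C=C/C=C/C(=O)O[C@H]1C=CC2=CC(=O)[C@H](O)C[C@]2(C)[C@H]1C | target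

## Step count and risks

Total step count: 16 (steps 1–9 core, steps 10–14 side chain, steps 15–16 union and deprotection).
Longest linear sequence: 11 steps (steps 1–9, 15, 16).

The three steps most likely to fail, most critical first:

Step 4. Facial selectivity may be poor: hydride could also enter syn to the C6 methyl if the two arms of the ketone are poorly distinguished on the catalyst, giving the trans alcohol. The fallback moves the reduction to a saturated ketone, where attack of a bulky borohydride anti to an α-methyl group is dependable. It sets out from 5: hydrogenation (H2, Pd/C, EtOAc) gives (2R,3R)-4,4-dimethoxy-2,3-dimethylcyclohexan-1-one F1. LiBH(s-Bu)3 in THF at −78 °C then gives (1S,2R,3R)-4,4-dimethoxy-2,3-dimethylcyclohexan-1-ol F2, and NaH with 4-methoxybenzyl chloride gives the corresponding 4-methoxybenzyl ether F3. PPTS in wet acetone gives (2R,3R,4S)-4-[(4-methoxybenzyl)oxy]-2,3-dimethylcyclohexan-1-one F4. Kinetic enolisation on the methylene side (LiN(i-Pr)2, Me3SiCl, −78 °C) gives the trimethylsilyl enol ether F5, and Saegusa–Ito dehydrogenation with Pd(OAc)2 in MeCN brings the route back at 9.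

Step 7. The hindered tetrasubstituted enolate may transfer a proton to the acceptor instead of forming the C–C bond. In addition, the ether-bearing carbon may lose its configuration through γ-deprotonation during the methoxide stage. The fallback makes the two bonds in two non-basic stages. It sets out from 9, which is converted (LiN(i-Pr)2, Me3SiCl, −78 °C) into the cross-conjugated trimethylsilyl dienol ether F6. Mukaiyama–Michael addition of F6 to but-3-en-2-one (BF3·OEt2, i-PrOH, CH2Cl2, −78 °C) should give diketone 13 with the same facial preference, and enamine aldol condensation of 13 (pyrrolidine, AcOH, toluene, rt → 60 °C) brings the route back at 15.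

Step 15. Acyl transfer to the hindered axial C6 hydroxyl may be slow, with competing isomerisation of the activated dienoyl unit. The fallback makes the ester bond with a small acyl group and completes the dienoate afterwards. It sets out from 20 and 25: 20 is esterified with diethylphosphonoacetic acid (DCC, DMAP, CH2Cl2) to give the C6 diethylphosphonoacetate F8. Aldehyde 25 is homologated by Wittig reaction with Ph3P=CHCHO (toluene, 80 °C) to (2E,4R)-4-methyl-4-[(triethylsilyl)oxy]hex-2-enal F7. Horner–Wadsworth–Emmons coupling of F8 with F7 under Masamune–Roush conditions (LiCl, i-Pr2NEt, MeCN, rt) should form the C2′=C3′ bond with E geometry and brings the route back at 31.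

Further compounds
F1 | step 4 | (2R,3R)-4,4-dimethoxy-2,3-dimethylcyclohexan-1-one | O=C1CCC(OC)(OC)[C@H](C)[C@H]1C
F2 | step 4 | (1S,2R,3R)-4,4-dimethoxy-2,3-dimethylcyclohexan-1-ol | O[C@H]1CCC(OC)(OC)[C@H](C)[C@H]1C
F3 | step 4 | 1-({[(1S,2R,3R)-4,4-dimethoxy-2,3-dimethylcyclohexyl]oxy}methyl)-4-methoxybenzene | COc1ccc(CO[C@H]2CCC(OC)(OC)[C@H](C)[C@H]2C)cc1
F4 | step 4 | (2R,3R,4S)-4-[(4-methoxybenzyl)oxy]-2,3-dimethylcyclohexan-1-one | COc1ccc(CO[C@H]2CCC(=O)[C@H](C)[C@H]2C)cc1
F5 | step 4 | {[(4S,5R,6R)-4-[(4-methoxybenzyl)oxy]-5,6-dimethylcyclohex-1-en-1-yl]oxy}trimethylsilane | COc1ccc(CO[C@H]2CC=C(O[Si](C)(C)C)[C@H](C)[C@H]2C)cc1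
F6 | step 7 | {[(3R,4S)-4-[(4-methoxybenzyl)oxy]-2,3-dimethylcyclohexa-1,5-dien-1-yl]oxy}trimethylsilane | COc1ccc(CO[C@H]2C=CC(O[Si](C)(C)C)=C(C)[C@H]2C)cc1
F7 | step 15 | (2E,4R)-4-methyl-4-[(triethylsilyl)oxy]hex-2-enal | CC[C@@](C)(O[Si](CC)(CC)CC)/C=C/C=O
F8 | step 15 | (3R,4aR,5R,6S)-4a,5-dimethyl-2-oxo-3-[(triethylsilyl)oxy]-2,3,4,4a,5,6-hexahydronaphthalen-6-yl 2-(diethoxyphosphoryl)acetate | CCOP(=O)(OCC)CC(=O)O[C@H]1C=CC2=CC(=O)[C@H](O[Si](CC)(CC)CC)C[C@]2(C)[C@H]1C
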